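All constants are invented; what happens was integrated by code.

Links were what I counted: each one closes two ends, and the chain length follows from the ends still open.

- grey: first end groups 0.31 M; second end groups 0.310 M; time 40 s
- ochre: first end groups 0.31 M; second end groups 0.310 M; time 120 s

    first end groups + second end groups ⇌ links + released group (K1 = 67, k1 = 9.27 L mol⁻¹ s⁻¹)
    second end groups → decomposed reagent (k2 = 0.00888 s⁻¹)
    released group → by-product carried off (k3 = 0.0345 s⁻¹)

- which of the two ends with the longer chains by the average number of monomer units in a chain (unreacted monomers counted as chains of one) ("neither" if they lie within 10 %) (grey / ochre / neither)
- average number of monomer units in a chain (unreacted monomers counted as chains of one) at the end, grey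
- average number of monomer units in a chain (unreacted monomers counted as chains of one) at the end, ochre

- each molecule carries two end groups: a chain counts once for every two ends that are left, dead ends included; the units are half of the end groups of the two monomers charged
- run time (grey): 40 s

1. I called the open share the part of the charged ends not closed by a link, dead ends included. The chain length was one over it, and with equal charges it was the fraction of first end groups left.

2. That fraction started steeply: in grey, first end groups had a half-life of 0.24 s by the forward step by itself, shorter than 20 s for the released group by its removal and 78 s for second end groups by decomposition.

3. So I put the knee at the balance of the link-forming step. Counting nothing as yet decomposed or carried off, I set reacted over left equal to the square root of 67, which put the fraction left at 10.9 %. This open share at the knee meant a chain of 9.17.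

4. Past the knee the curve crept down as the released group was carried off. For grey I let that group decay to 22.4 % of the charge, and the balance gave 5.46 % left. But decomposition leaves first end groups unpaired. From the mean of those two fractions I reckoned 2.90 % decomposed, and the balance with that gap gave 7.10 % left, a chain of 14.1.

5. For ochre I let the released group decay in the same way, to 1.42 %. To grey's decomposed share I added the further time's decomposition, reckoned on half of the second end groups I had left in grey, which gave 4.39 % decomposed. The same balance then gave 4.79 % left, a chain of 20.9. In my reckoning, ochre's curve was running towards the decomposed share as its level.

The forecast chose ochre, with 11.9 (10.8 to 13) for grey and 16.4 (14.8 to 18) for ochre, saying that “removal of the released group slowly pulls it forward”. My chains were longer than its values in both flasks.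

The simulation gave ochre, with 12.9 for grey and 19.1 for ochre.

Grey's open share at 40.0 s stood at 7.75 %, less than the knee's 10.9 %. The neighbouring flask was ochre with 0.53 M of first end groups, so second end groups came to 0.585 equiv and were the limiting reagent, with 0.035 % of them left. Its links stood at 58.0 % of the first end groups charged. Its open share was therefore 26.8 %, more than the 10.9 % I had reckoned at the knee for equal charges, and its chain length was 3.73.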